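**Plan**

- Labels: ring A = butenolide (C1, O2, C3, C3a, C7a); ring B = C3a–C4–C5–C6–C7–C7a; ring C = cyclobutane (C6, C7, C3', C8'); ring D = lactone (C3', O2', C1', C7a', C3a'); ring E = benzo ring; C8 = butylidene CH; C9' = first propyl carbon.
- Ring A is cut at O2–C3 (silver-catalysed lactonisation) and C3–C3a (Sonogashira coupling), leading back to a dioxinone that masks the C3a ketone and the C1 carboxyl.
- Rings D and E share the C3a'–C7a' bond and both hang from the quaternary carbinol carbon C3', which carries O2' and C3a'. C3a'–C7a', C4'–C5' and C6'–C7' are therefore cut together, giving an ethynyl group on C3', a propynoate on O2' and acetylene.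
- Further cuts: O2'–C1' (acylation), C3'–C3a' (ethynylation of a cyclobutanone), C6–C7 and C3'–C8' (intramolecular keteniminium–alkene cycloaddition), C4–C5 (dienolate alkylation), C7–C7a (Negishi coupling).
- Forward: the dioxinone is bought; rings B and C close together; rings D and E close together in the cyclotrimerisation; ring A closes last.
- Stereochemistry: C6, C7 and C8' come from the (2+2) step (cis fusion from the tether, endo propyl from the (Z)-alkene, absolute sense from a C2-symmetric pyrrolidine auxiliary); C3' from convex-face ethynylation; the (Z)-C3=C8 bond from anti oxymetalation.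

Key step: step 11

Assumption: the (2S,5S)-2,5-dimethylpyrrolidinium group is taken to direct the alkene to the keteniminium face that gives (6S,7R,8'R)-14; if the opposite sense is found, the (2R,5R)-amine is used in step 2 and nothing else changes.

**Step 1**
Reactants: 1 (Z)-hex-2-en-1-ol
Product: 2 (Z)-1-bromohex-2-ene
Conditions: CBr4, PPh3, CH2Cl2, 0 °C
Reagents that add atoms: carbon tetrabromide, BrC(Br)(Br)Br
Why: Appel bromination replaces the primary allylic hydroxyl by SN2 attack of bromide on the alkoxyphosphonium ion at 0 °C, where the (Z)-alkene should neither transpose nor isomerise.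

**Step 2**
Reactants: 3 (2S,5S)-2,5-dimethylpyrrolidine; 4 bromoacetyl bromide
Product: 5 2-bromo-1-[(2S,5S)-2,5-dimethylpyrrolidin-1-yl]ethan-1-one
Conditions: K2CO3, CH2Cl2/H2O, 0 °C
Reagents that add atoms: none
Why: Schotten–Baumann N-acylation, in which the acyl bromide is far more electrophilic than the alkyl bromide, so only the amide should form and the two stereocentres of the amine are untouched.

**Step 3**
Reactants: 6 2,2,6-trimethyl-4H-1,3-dioxin-4-one
Product: 7 5-iodo-2,2,6-trimethyl-4H-1,3-dioxin-4-one
Conditions: N-iodosuccinimide, AcOH, rt, dark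
Reagents that add atoms: N-iodosuccinimide, O=C1CCC(=O)N1I
Why: Electrophilic iodination at C5, the enol-ether β-carbon and only nucleophilic ring carbon of the dioxinone, followed by loss of the proton.

**Step 4**
Reactants: 5 2-bromo-1-[(2S,5S)-2,5-dimethylpyrrolidin-1-yl]ethan-1-one; 7 5-iodo-2,2,6-trimethyl-4H-1,3-dioxin-4-one
Product: 9 5-{2-[(2S,5S)-2,5-dimethylpyrrolidin-1-yl]-2-oxoethyl}-2,2,6-trimethyl-4H-1,3-dioxin-4-one, via bromozinc amide enolate 8 (not isolated)
Conditions: Zn dust (Me3SiCl-activated), THF, rt; then 7, Pd2(dba)3 (2.5 mol %), XPhos (10 mol %), THF, 50 °C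
Reagents that add atoms: none
Why: Negishi-type cross-coupling of a Reformatsky reagent: zinc inserts into the α-bromo amide, the vinylic C5–I bond adds oxidatively to zerovalent palladium, and transmetalation and reductive elimination form the C7–C7a bond without the amide ever meeting acidic dehydrating conditions next to a ketone.

**Step 5**
Reactants: 9 5-{2-[(2S,5S)-2,5-dimethylpyrrolidin-1-yl]-2-oxoethyl}-2,2,6-trimethyl-4H-1,3-dioxin-4-one; 2 (Z)-1-bromohex-2-ene
Product: 11 5-{2-[(2S,5S)-2,5-dimethylpyrrolidin-1-yl]-2-oxoethyl}-6-[(Z)-hept-3-en-1-yl]-2,2-dimethyl-4H-1,3-dioxin-4-one, via lithium dienolate 10 (not isolated)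
Conditions: LiN(SiMe3)2, THF/DMPU, −78 °C; then 2, −78 → −40 °C
Reagents that add atoms: none
Why: Vinylogous (γ) alkylation of the dioxinone dienolate: the silylamide base should remove only the more acidic C6-methyl proton (the amide CH2 is several pKa units weaker), C5 is blocked, and SN2 attack on the primary allylic bromide forms C4–C5 with the (Z)-alkene intact.

**Step 6**
Reactants: 11 5-{2-[(2S,5S)-2,5-dimethylpyrrolidin-1-yl]-2-oxoethyl}-6-[(Z)-hept-3-en-1-yl]-2,2-dimethyl-4H-1,3-dioxin-4-one
Product: 14 (6S,7R,8'R)-dioxinone-fused endo-propyl cyclobutanone, via keteniminium triflate 12 (not isolated), via cyclobutaniminium triflate 13 (not isolated)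
Conditions: Tf2O, 2,4,6-collidine, ClCH2CH2Cl, 0 → 80 °C; then H2O, aq. NaHCO3, rt
Reagents that add atoms: water, O
Why: Amide O-triflation and loss of triflic acid give the keteniminium ion, which adds across the tethered alkene in an intramolecular keteniminium–alkene (2+2) cycloaddition forming C3'–C8' and C7–C6: the tether through the cis C3a=C7a bond enforces the cis B/C fusion, suprafacial addition to the (Z)-alkene keeps propyl cis to C5 (endo), and the C2-symmetric pyrrolidinium, which has a single keteniminium geometry, is expected to shield one face so that C6, C7 and C8' arise as 6S,7R,8'R before mild hydrolysis of the iminium salt.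

**Step 7**
Reactants: 14 (6S,7R,8'R)-dioxinone-fused endo-propyl cyclobutanone; 15 ethynylmagnesium bromide
Product: 16 (3'R,6S,7R,8'R)-C3' ethynyl carbinol
Conditions: HC≡CMgBr, CeCl3, THF, −78 °C; then H2O
Reagents that add atoms: none
Why: 1,2-Addition of the Grignard reagent (made less basic by CeCl3) to the strained ketone should occur on the convex face flanked by H7 and H8', because propyl and ring B block the other face, which sets C3' with ethynyl syn to H7/H8' and hydroxyl syn to propyl.

**Step 8**
Reactants: 17 3-(trimethylsilyl)prop-2-ynoic acid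
Product: 18 3-(trimethylsilyl)prop-2-ynoyl chloride
Conditions: (COCl)2, DMF (cat.), CH2Cl2, 0 °C → rt; used crude
Reagents that add atoms: oxalyl chloride, O=C(Cl)C(=O)Cl
Why: Acid chloride formation through the Vilsmeier-type chloroiminium catalyst, with the silyl cap protecting the alkyne against HCl addition.

**Step 9**
Reactants: 16 (3'R,6S,7R,8'R)-C3' ethynyl carbinol; 18 3-(trimethylsilyl)prop-2-ynoyl chloride
Product: 20 C3' ethynyl 3-(trimethylsilyl)propynoate, via lithium alkoxide 19 (not isolated)
Conditions: LiN(SiMe3)2 (1.0 equiv), THF, −78 °C; then 18, −78 → 0 °C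
Reagents that add atoms: none
Why: O-Acylation of a preformed lithium alkoxide by a slim, highly electrophilic alkynoyl chloride, the way congested tertiary ethynyl carbinols are usually esterified, with the silyl group preventing conjugate addition and polymerisation of the propynoate.

**Step 10**
Reactants: 20 C3' ethynyl 3-(trimethylsilyl)propynoate
Product: 21 C3' ethynyl propynoate (diyne ester)
Conditions: Bu4NF, AcOH, THF, −20 °C
Reagents that add atoms: none
Why: Fluoride-induced protodesilylation of the alkynylsilane, buffered by acetic acid so that the propynoate ester is neither cleaved nor attacked in a conjugate sense.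

**Step 11**
Reactants: 21 C3' ethynyl propynoate (diyne ester); 22 acetylene
Product: 23 dioxinone-fused spiro phthalide
Conditions: Cp*RuCl(cod) (5 mol %), HC≡CH (1 atm), ClCH2CH2Cl, rt, slow addition of 21
Reagents that add atoms: none
Why: After loss of cod the Cp*RuCl fragment (divalent ruthenium) binds both alkynes of 21 and couples them oxidatively to a ruthenacyclopentadiene (tetravalent ruthenium), forming C3a'–C7a'; acetylene then inserts and reductive elimination forms C4'–C5' and C6'–C7' and releases the arene. The closest known reaction type is the ruthenium- or rhodium-catalysed (2+2+2) cycloaddition of ester- or ether-tethered 1,6-diynes with alkynes to phthalides and spiro-fused phthalans. Ring D closes in the oxidative coupling as the five-membered ring spanned by the C3'–O2'–C1' tether, and ring E closes by acetylene insertion and reductive elimination, a metal-templated assembly of three alkynes. No stereocentre is formed or touched, so C3' keeps the configuration set in step 7. The step needs cross-cyclotrimerisation to win over diyne self-coupling: the quaternary C3' speeds the intramolecular coupling (gem-disubstituent effect), the crowded ruthenacycle should accept only the small acetylene from a saturated solution while 21 is added slowly, the tetrasubstituted electron-poor C3a=C7a bond is not a competent 2π partner, and acetylene being symmetrical leaves no regiochemical question.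

**Step 12**
Reactants: 23 dioxinone-fused spiro phthalide
Product: 25 tert-butyl β-keto ester (C3a ketone and C7a ester), via acylketene 24 (not isolated)
Conditions: t-BuOH (10 equiv), toluene, 110 °C, sealed tube
Reagents that add atoms: tert-butanol, CC(C)(C)O
Why: Thermal retro-hetero-Diels–Alder loss of acetone from the dioxinone gives the acylketene, which tert-butanol traps as the β-keto ester; the C7a centre formed is inconsequential because it is enolised in the next step.

**Step 13**
Reactants: 25 tert-butyl β-keto ester (C3a ketone and C7a ester)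
Product: 26 C3a enol triflate tert-butyl ester
Conditions: Tf2O, i-Pr2NEt, CH2Cl2, −78 °C
Reagents that add atoms: trifluoromethanesulfonic anhydride, O=S(=O)(OS(=O)(=O)C(F)(F)F)C(F)(F)F
Why: O-Sulfonylation of the conjugated β-keto ester enol (enol triflate formation), which can only place the double bond at C3a=C7a.

**Step 14**
Reactants: 26 C3a enol triflate tert-butyl ester; 27 pent-1-yne
Product: 28 C3a pent-1-ynyl tert-butyl ester
Conditions: PdCl2(PPh3)2 (5 mol %), CuI (10 mol %), Et3N, DMF, rt
Reagents that add atoms: none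
Why: Sonogashira coupling: the electron-poor vinyl triflate adds oxidatively to zerovalent palladium, the copper acetylide of pent-1-yne transmetalates, and reductive elimination forms C3–C3a.

**Step 15**
Reactants: 28 C3a pent-1-ynyl tert-butyl ester
Product: 29 enynoic acid
Conditions: CF3CO2H, CH2Cl2, 0 °C
Reagents that add atoms: none
Why: Acidolysis of the tert-butyl ester with loss of isobutene frees the C1 acid without base, so the phthalide ring D is never opened.

**Step 16**
Reactants: 29 enynoic acid
Product: 30 target spiro bis-lactone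
Conditions: AgNO3 (10 mol %), acetone, rt, dark
Reagents that add atoms: none
Why: Silver-catalysed 5-exo-dig cycloisomerisation of a (Z)-2-en-4-ynoic acid: anti attack of the carboxylate on the silver-bound alkyne and protodemetalation form O2–C3 and should give the (Z)-butylidene group with propyl syn to O2.

**Compound list**

1 | (Z)-hex-2-en-1-ol | CCC/C=C\CO | starting material
2 | (Z)-1-bromohex-2-ene | CCC/C=C\CBr | intermediate
3 | (2S,5S)-2,5-dimethylpyrrolidine | C[C@H]1CC[C@H](C)N1 | starting material
4 | bromoacetyl bromide | BrCC(Br)=O | starting material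
5 | 2-bromo-1-[(2S,5S)-2,5-dimethylpyrrolidin-1-yl]ethan-1-one | O=C(CBr)N1[C@@H](C)CC[C@@H]1C | intermediate
6 | 2,2,6-trimethyl-4H-1,3-dioxin-4-one | CC1=CC(=O)OC(C)(C)O1 | starting material
7 | 5-iodo-2,2,6-trimethyl-4H-1,3-dioxin-4-one | CC1=C(I)C(=O)OC(C)(C)O1 | intermediate
8 | bromozinc amide enolate (Reformatsky reagent from 5, formed in the flask) | Br[Zn]CC(=O)N1[C@@H](C)CC[C@@H]1C | intermediate
9 | 5-{2-[(2S,5S)-2,5-dimethylpyrrolidin-1-yl]-2-oxoethyl}-2,2,6-trimethyl-4H-1,3-dioxin-4-one | CC1=C(CC(=O)N2[C@@H](C)CC[C@@H]2C)C(=O)OC(C)(C)O1 | intermediate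
10 | lithium dienolate of 9 (4-lithiooxy-6-methylene form, formed in the flask) | C=C1OC(C)(C)OC(O[Li])=C1CC(=O)N1[C@@H](C)CC[C@@H]1C | intermediate
11 | 5-{2-[(2S,5S)-2,5-dimethylpyrrolidin-1-yl]-2-oxoethyl}-6-[(Z)-hept-3-en-1-yl]-2,2-dimethyl-4H-1,3-dioxin-4-one | CCC/C=C\CCC1=C(CC(=O)N2[C@@H](C)CC[C@@H]2C)C(=O)OC(C)(C)O1 | intermediate
12 | keteniminium triflate of 11 (N-ethenylidene-(2S,5S)-2,5-dimethylpyrrolidinium, formed in the flask) | CCC/C=C\CCC1=C(C=C=[N+]2[C@@H](C)CC[C@@H]2C)C(=O)OC(C)(C)O1.[O-]S(=O)(=O)C(F)(F)F | intermediate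
13 | cyclobutaniminium triflate (C3' iminium of 14 with the auxiliary, formed in the flask) | CC1(C)OC(=O)C2=C(O1)CC[C@H]1[C@@H](CCC)C(=[N+]3[C@@H](C)CC[C@@H]3C)[C@@H]21.[O-]S(=O)(=O)C(F)(F)F | intermediate
14 | (6S,7R,8'R)-cyclobutanone: 2,2-dimethyl-1,3-dioxin-4-one fused across C3a–C7a of ring B; ring B cis-fused at C6–C7 to cyclobutanone ring C; C3' ketone on C7; 8'-propyl cis to C5 (endo); H6, H7 and H8' on one face | CC1(C)OC(=O)C2=C(O1)CC[C@H]1[C@@H](CCC)C(=O)[C@@H]21 | intermediate
15 | ethynylmagnesium bromide | C#C[Mg]Br | starting material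
16 | (3'R,6S,7R,8'R)-C3' ethynyl carbinol: ethynyl syn to H7 and H8', hydroxyl syn to propyl and ring B | CC1(C)OC(=O)C2=C(O1)CC[C@H]1[C@@H](CCC)[C@@](C#C)(O)[C@@H]21 | intermediate
17 | 3-(trimethylsilyl)prop-2-ynoic acid | C[Si](C)(C)C#CC(=O)O | starting material
18 | 3-(trimethylsilyl)prop-2-ynoyl chloride | C[Si](C)(C)C#CC(=O)Cl | intermediate
19 | lithium alkoxide of 16 (formed in the flask) | CC1(C)OC(=O)C2=C(O1)CC[C@H]1[C@@H](CCC)[C@@](C#C)(O[Li])[C@@H]21 | intermediate
20 | (3'R,6S,7R,8'R)-C3' ethynyl 3-(trimethylsilyl)propynoate | CC1(C)OC(=O)C2=C(O1)CC[C@H]1[C@@H](CCC)[C@@](C#C)(OC(=O)C#C[Si](C)(C)C)[C@@H]21 | intermediate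
21 | (3'R,6S,7R,8'R)-C3' ethynyl propynoate (dioxinone-fused diyne ester) | CC1(C)OC(=O)C2=C(O1)CC[C@H]1[C@@H](CCC)[C@@](C#C)(OC(=O)C#C)[C@@H]21 | intermediate
22 | acetylene | C#C | starting material
23 | (3'R,6S,7R,8'R)-dioxinone-fused spiro phthalide: rings D and E spiro at C3', aryl carbon C3a' syn to H7 and H8', O2' syn to propyl | CC1(C)OC(=O)C2=C(O1)CC[C@H]1[C@@H](CCC)[C@@]3(OC(=O)c4ccccc43)[C@@H]21 | intermediate
24 | acylketene (C7a ketene, C3a ketone, formed in the flask) | O=C=C1C(=O)CC[C@H]2[C@@H](CCC)[C@@]3(OC(=O)c4ccccc43)[C@@H]12 | intermediate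
25 | tert-butyl β-keto ester (C3a ketone, C7a tert-butoxycarbonyl, C7a epimers and enol) | CC(C)(C)OC(=O)C1C(=O)CC[C@H]2[C@@H](CCC)[C@@]3(OC(=O)c4ccccc43)[C@@H]12 | intermediate
26 | C3a enol triflate, C7a tert-butyl ester | CC(C)(C)OC(=O)C1=C(OS(=O)(=O)C(F)(F)F)CC[C@H]2[C@@H](CCC)[C@@]3(OC(=O)c4ccccc43)[C@@H]12 | intermediate
27 | pent-1-yne | CCCC#C | starting material
28 | C3a pent-1-ynyl, C7a tert-butyl ester | CC(C)(C)OC(=O)C1=C(C#CCCC)CC[C@H]2[C@@H](CCC)[C@@]3(OC(=O)c4ccccc43)[C@@H]12 | intermediate
29 | enynoic acid (C3a pent-1-ynyl, C7a carboxylic acid) | OC(=O)C1=C(C#CCCC)CC[C@H]2[C@@H](CCC)[C@@]3(OC(=O)c4ccccc43)[C@@H]12 | intermediate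
30 | target (3'R,6S,7R,8'R,Z)-spiro bis-lactone | CCC/C=C1\OC(=O)C2=C1CC[C@H]1[C@@H](CCC)[C@@]3(OC(=O)c4ccccc43)[C@@H]21 | target

**Step count and risks**

Total step count: 16 (steps 1, 2 and 8 prepare side components).
Longest linear sequence: 13 steps, from 6 to 30 through steps 3–7 and 9–16.

Steps most likely to fail:

1. Step 6. The dioxinone carbonyl oxygen sits 1,5 to the keteniminium carbon and may capture it as a five-membered cyclic cation faster than the alkene adds. Facial control by the auxiliary may be incomplete, and the endo propyl group may epimerise through the enamine of the iminium salt. Fallback: a neutral ketene and a resolution, setting out from 7. The zinc reagent tert-butyl 2-(bromozincio)acetate F1 (from tert-butyl bromoacetate and zinc) is coupled with 7 under the palladium conditions of step 4 to give tert-butyl 2-(2,2,6-trimethyl-4-oxo-4H-1,3-dioxin-5-yl)acetate F2. Alkylation with 2 as in step 5 gives the heptenyl tert-butyl ester F3, and CF3CO2H in CH2Cl2 gives the acetic acid F4. Oxalyl chloride gives the acid chloride F5, and Et3N in toluene at 80 °C gives the vinylketene F6, which has no cationic centre. Its intramolecular ketene–alkene (2+2) cycloaddition should give the racemic cyclobutanone, that is 14 with its mirror image ent-14 F7. Preparative HPLC on a chiral stationary phase isolates 14, where the route is rejoined.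

2. Step 5. The base may also deprotonate the amide CH2, the dienolate may alkylate twice or at C5, and it may fragment before it is alkylated. Fallback: both side chains are installed on an open-chain β-keto ester and the dioxinone is closed last, setting out from 2. tert-Butyl acetoacetate is doubly deprotonated (NaH, then n-BuLi, THF, 0 °C) and alkylated at the terminal carbon with 2 to give tert-butyl (Z)-3-oxodec-6-enoate F8. Alkylation at C2 with 5 (K2CO3, acetone) gives tert-butyl (Z)-2-{2-[(2S,5S)-2,5-dimethylpyrrolidin-1-yl]-2-oxoethyl}-3-oxodec-6-enoate F9. Acetone, (CF3CO)2O and CF3CO2H at 0 °C close the dioxinone and give 11. This ring closure is kept short and cold because the keto amide can also cyclodehydrate.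

3. Step 9. O-Acylation of the alkoxide, which is flanked on its own face by propyl and ring B, may be slow, so that proton transfer to the acetylide or the dioxinone dienolate and C-acylation take over. Fallback: a tether at the ether oxidation level, setting out from 16. KH and propargyl bromide in THF at 0 °C (Williamson etherification) give the C3' ethynyl propargyl ether F10. The Cp*RuCl(cod)/acetylene cyclotrimerisation of step 11 then forms the same three bonds and closes rings D and E as the spiro 1',3'-dihydroisobenzofuran F11. Benzylic oxidation of the C1' methylene with pyridinium chlorochromate, (C5H5NH)[CrO3Cl], in refluxing CH2Cl2 gives 23, where the route is rejoined.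

**Further compounds**

F1 | step 6 | tert-butyl 2-(bromozincio)acetate | Br[Zn]CC(=O)OC(C)(C)C
F2 | step 6 | tert-butyl 2-(2,2,6-trimethyl-4-oxo-4H-1,3-dioxin-5-yl)acetate | CC1=C(CC(=O)OC(C)(C)C)C(=O)OC(C)(C)O1
F3 | step 6 | tert-butyl 2-{6-[(Z)-hept-3-en-1-yl]-2,2-dimethyl-4-oxo-4H-1,3-dioxin-5-yl}acetate | CCC/C=C\CCC1=C(CC(=O)OC(C)(C)C)C(=O)OC(C)(C)O1
F4 | step 6 | 2-{6-[(Z)-hept-3-en-1-yl]-2,2-dimethyl-4-oxo-4H-1,3-dioxin-5-yl}acetic acid | CCC/C=C\CCC1=C(CC(=O)O)C(=O)OC(C)(C)O1
F5 | step 6 | 2-{6-[(Z)-hept-3-en-1-yl]-2,2-dimethyl-4-oxo-4H-1,3-dioxin-5-yl}acetyl chloride | CCC/C=C\CCC1=C(CC(=O)Cl)C(=O)OC(C)(C)O1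
F6 | step 6 | vinylketene, 5-(2-oxoethenyl)-6-[(Z)-hept-3-en-1-yl]-2,2-dimethyl-4H-1,3-dioxin-4-one | CCC/C=C\CCC1=C(C=C=O)C(=O)OC(C)(C)O1
F7 | step 6 | ent-14, (6R,7S,8'S)-cyclobutanone | CC1(C)OC(=O)C2=C(O1)CC[C@@H]1[C@H](CCC)C(=O)[C@H]21
F8 | step 5 | tert-butyl (Z)-3-oxodec-6-enoate | CCC/C=C\CCC(=O)CC(=O)OC(C)(C)C
F9 | step 5 | tert-butyl (Z)-2-{2-[(2S,5S)-2,5-dimethylpyrrolidin-1-yl]-2-oxoethyl}-3-oxodec-6-enoate | CCC/C=C\CCC(=O)C(CC(=O)N1[C@@H](C)CC[C@@H]1C)C(=O)OC(C)(C)C
F10 | step 9 | (3'R,6S,7R,8'R)-C3' ethynyl propargyl ether | CC1(C)OC(=O)C2=C(O1)CC[C@H]1[C@@H](CCC)[C@@](C#C)(OCC#C)[C@@H]21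
F11 | step 9 | (3'R,6S,7R,8'R)-dioxinone-fused spiro 1',3'-dihydroisobenzofuran | CC1(C)OC(=O)C2=C(O1)CC[C@H]1[C@@H](CCC)[C@@]3(OCc4ccccc43)[C@@H]21
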